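**Retrosynthetic overview**

1. The target, 2,5-dihydroxy-3-hexadecyl-1,4-benzoquinone, is taken back to 3-hexadecylbenzene-1,2,4,5-tetrol; the last step is only a two-electron aerial oxidation and forms no skeletal bond.
2. Feature used: on the single six-membered carbocycle (tetrol numbering: chain on C3, hydrogen on C6) the oxygens on C2 and C4 flank the chain as in a 2-alkylresorcinol, and the oxygens on C1 and C5 each sit ortho to one of these and para to the other, exactly where a resorcinol is formylated.
3. Key disconnection: the C1–O and C5–O bonds both come from a twofold Dakin aryl carbon-to-oxygen shift on 5-hexadecyl-4,6-dihydroxybenzene-1,3-dicarbaldehyde, the two formyl carbons leaving as formic acid.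
4. The dialdehyde comes from double Duff formylation of 2-hexadecylresorcinol, made by C2-lithiation/alkylation of 1,3-dimethoxybenzene with 1-bromohexadecane and BBr3 demethylation.
5. No ring is built: the benzene ring is bought and decorated, and there is no stereocentre.

Key step: step 4

Remark: the target SMILES shows one of two degenerate tautomers of a 2,5-dihydroxy-1,4-benzoquinone; both are the same compound.

**Route**

Step 1
Reactants: 1 1,3-dimethoxybenzene; 2 1-bromohexadecane
Product: 4 2-hexadecyl-1,3-dimethoxybenzene, via 2,6-dimethoxyphenyllithium 3 (not isolated)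
Conditions: 1 (1.3 equiv), n-BuLi (1.25 equiv), THF, 0 °C to rt; then 2 (1.0 equiv), 0 °C to reflux; aq. NH4Cl
Reagents that add atoms: n-butyllithium, [Li]CCCC (its lithium stands in intermediate 3 only; product 4 holds atoms of 1 and 2 alone)
Why: Directed ortho-metalation removes the C2 hydrogen flanked by both methoxy groups, and the aryllithium should displace bromide from the primary alkyl bromide in an SN2 alkylation, the bromide being the limiting partner so that no long-chain halide remains to be separated.

Step 2
Reactants: 4 2-hexadecyl-1,3-dimethoxybenzene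
Product: 5 2-hexadecylbenzene-1,3-diol (2-hexadecylresorcinol)
Conditions: BBr3 (3 equiv), CH2Cl2, −78 °C to rt; then H2O
Reagents that add atoms: none
Why: Lewis-acid ether cleavage with BBr3, in which bromide attacks the methyl group of each boron-bound aryl methyl ether, should free both phenols while the saturated chain is inert.

Step 3
Reactants: 5 2-hexadecylbenzene-1,3-diol; 6 hexamethylenetetramine
Product: 8 5-hexadecyl-4,6-dihydroxybenzene-1,3-dicarbaldehyde, via bis-aldimine 7 (not isolated)
Conditions: 6 (4 equiv), CF3CO2H, reflux; then 4 M aq. HCl, 80 °C
Reagents that add atoms: hexamethylenetetramine 6, C1N2CN3CN1CN(C2)C3 (both formyl carbons, and the nitrogens of 7); water, O (both formyl oxygens)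
Why: In this Duff formylation, iminium ions from protonated hexamethylenetetramine should substitute C4 and C6, the only free positions ortho to one hydroxyl and para to the other (C2 carries the chain, C5 is meta to both), after which the benzylic amines are dehydrogenated to the imine stage 7 by hydride transfer to further iminium ion and aqueous acid hydrolyses them to the two formyl groups.

Step 4
Reactants: 8 5-hexadecyl-4,6-dihydroxybenzene-1,3-dicarbaldehyde
Product: 10 3-hexadecylbenzene-1,2,4,5-tetrol, via diformate 9 (not isolated)
Conditions: 30% aq. H2O2 (2.2 equiv), B(OH)3 (5 equiv), conc. H2SO4 (cat.), degassed THF, 0 °C to rt, Ar; then degassed 1 M HCl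
Reagents that add atoms: hydrogen peroxide, OO (the two new phenolic oxygens)
Why: Hydrogen peroxide adds to each formyl carbon to give a hydroxy-hydroperoxide adduct, which boric acid is taken to esterify so that the O–O bond is primed to break; the ring carbon then shifts from the formyl carbon to oxygen, forming the C1–O and C5–O bonds and leaving aryl formate 9, which the aqueous acid hydrolyses to the phenol and formic acid. This is the Dakin oxidation, known for salicylaldehyde, 4-hydroxybenzaldehyde and 2,4-dihydroxybenzaldehyde, used here twice on one ring. No ring is closed and no stereocentre is formed. The step needs aryl migration to beat hydride migration (which would give the carboxylic acid) at both formyl groups, and each migrating ring carbon has one hydroxyl ortho and one para, the best donor pattern for a shift to electron-poor oxygen. It also needs the electron-rich polyphenols to survive the oxidant, which the acidic borate medium (phenols un-ionised, each 1,2-diol pair held as a borate ester), the small excess of peroxide and the exclusion of air should secure. Any tetrol that is oxidised on work-up goes to the target itself, so that side reaction costs no material.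

Step 5
Reactants: 10 3-hexadecylbenzene-1,2,4,5-tetrol
Product: 11 2,5-dihydroxy-3-hexadecylcyclohexa-2,5-diene-1,4-dione (target)
Conditions: air, THF–sat. aq. NaHCO3, rt; then 1 M HCl
Reagents that add atoms: none
Why: Autoxidation of a hydroxyhydroquinone: in bicarbonate the partly ionised tetrol should pass two electrons to dioxygen to give the 2,5-dihydroxy-1,4-benzoquinone, whose delocalised vinylogous-acid anion resists further oxidation, and either para pair of oxygens leads to the same compound, so no regiochemical question arises.

**Compound list**

1 | 1,3-dimethoxybenzene | COc1cccc(OC)c1 | starting material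
2 | 1-bromohexadecane | CCCCCCCCCCCCCCCCBr | starting material
3 | 2,6-dimethoxyphenyllithium | [Li]c1c(OC)cccc1OC | intermediate (not isolated)
4 | 2-hexadecyl-1,3-dimethoxybenzene | CCCCCCCCCCCCCCCCc1c(OC)cccc1OC | intermediate
5 | 2-hexadecylbenzene-1,3-diol (2-hexadecylresorcinol) | CCCCCCCCCCCCCCCCc1c(O)cccc1O | intermediate
6 | hexamethylenetetramine | C1N2CN3CN1CN(C2)C3 | starting material
7 | 2-hexadecyl-4,6-bis(iminomethyl)benzene-1,3-diol (the Duff bis-iminium stage, written in its simplest form as the N-unsubstituted bis-aldimine) | CCCCCCCCCCCCCCCCc1c(O)c(C=N)cc(C=N)c1O | intermediate (not isolated)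
8 | 5-hexadecyl-4,6-dihydroxybenzene-1,3-dicarbaldehyde | CCCCCCCCCCCCCCCCc1c(O)c(C=O)cc(C=O)c1O | intermediate
9 | 5-hexadecyl-4,6-dihydroxy-1,3-phenylene diformate | CCCCCCCCCCCCCCCCc1c(O)c(OC=O)cc(OC=O)c1O | intermediate (not isolated)
10 | 3-hexadecylbenzene-1,2,4,5-tetrol | CCCCCCCCCCCCCCCCc1c(O)c(O)cc(O)c1O | intermediate
11 | 2,5-dihydroxy-3-hexadecylcyclohexa-2,5-diene-1,4-dione | CCCCCCCCCCCCCCCCC1=C(O)C(=O)C=C(O)C1=O | target

**Step count**

Total step count: 5. Longest linear sequence: 5 steps (1 → 4 → 5 → 8 → 10 → 11).

**Steps most likely to fail and their fallbacks**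

Step 4 (key step). The risk is over-oxidation: once the first formyl group has become a hydroxyl, the trihydroxybenzaldehyde stage may be oxidised to a quinone or cleaved by peroxide before the second aryl shift takes place. The fallback sets out from dialdehyde 8 and keeps the phenols masked until the oxidant is gone.
- Benzylation of both phenols (BnBr, K2CO3, DMF, 60 °C) should give 4,6-bis(benzyloxy)-5-hexadecylbenzene-1,3-dicarbaldehyde F1.
- Baeyer–Villiger oxidation with mCPBA in CH2Cl2 (NaHCO3 buffer) should give 4,6-bis(benzyloxy)-5-hexadecyl-1,3-phenylene diformate F2.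
- Hydrolysis with KOH in MeOH–H2O under argon, then HCl, should give 4,6-bis(benzyloxy)-5-hexadecylbenzene-1,3-diol F3.
- Hydrogenolysis (H2, Pd/C, EtOAc) removes both benzyl groups under reducing conditions, and the route is rejoined at tetrol 10.

Step 3. The risk is that the double formylation stalls after the first formyl group has deactivated the ring, or that the aminomethylated resorcinol condenses to polymeric material in hot acid. The fallback sets out from 2-hexadecyl-1,3-dimethoxybenzene 4 and bypasses 5.
- Bromination with NBS (2.1 equiv, MeCN, rt) at the two positions para to a methoxy group should give 1,5-dibromo-3-hexadecyl-2,4-dimethoxybenzene F4.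
- Double bromine–lithium exchange (t-BuLi, 4.4 equiv, THF, −78 °C) should give 3-hexadecyl-2,4-dimethoxy-1,5-phenylenedilithium F5.
- Quenching with DMF and aqueous acid should give 5-hexadecyl-4,6-dimethoxybenzene-1,3-dicarbaldehyde F6.
- BBr3 in CH2Cl2 cleaves both carbonyl-flanked methyl ethers, and the route is rejoined at dialdehyde 8.

Step 1. The risk is a sluggish SN2 reaction of the doubly ortho-substituted aryllithium with the long-chain bromide, with competing elimination to hexadecene and incomplete conversion that leaves greasy, hard-to-separate mixtures. The fallback sets out from 1,3-dimethoxybenzene 1 (through the same lithio compound 3) and replaces alkylation by carbonyl addition.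
- Addition of 3 to commercial hexadecanal (THF, −78 °C to rt) should give racemic 1-(2,6-dimethoxyphenyl)hexadecan-1-ol F7.
- Ionic hydrogenation (Et3SiH, CF3CO2H, CH2Cl2, 0 °C to rt) removes the benzylic hydroxyl through the doubly methoxy-stabilised benzylic cation, and the route is rejoined at 2-hexadecyl-1,3-dimethoxybenzene 4.

**Further compounds**

F1 | step 4 | 4,6-bis(benzyloxy)-5-hexadecylbenzene-1,3-dicarbaldehyde | CCCCCCCCCCCCCCCCc1c(OCc2ccccc2)c(C=O)cc(C=O)c1OCc1ccccc1
F2 | step 4 | 4,6-bis(benzyloxy)-5-hexadecyl-1,3-phenylene diformate | CCCCCCCCCCCCCCCCc1c(OCc2ccccc2)c(OC=O)cc(OC=O)c1OCc1ccccc1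
F3 | step 4 | 4,6-bis(benzyloxy)-5-hexadecylbenzene-1,3-diol | CCCCCCCCCCCCCCCCc1c(OCc2ccccc2)c(O)cc(O)c1OCc1ccccc1
F4 | step 3 | 1,5-dibromo-3-hexadecyl-2,4-dimethoxybenzene | CCCCCCCCCCCCCCCCc1c(OC)c(Br)cc(Br)c1OC
F5 | step 3 | 3-hexadecyl-2,4-dimethoxy-1,5-phenylenedilithium | CCCCCCCCCCCCCCCCc1c(OC)c([Li])cc([Li])c1OC
F6 | step 3 | 5-hexadecyl-4,6-dimethoxybenzene-1,3-dicarbaldehyde | CCCCCCCCCCCCCCCCc1c(OC)c(C=O)cc(C=O)c1OC
F7 | step 1 | 1-(2,6-dimethoxyphenyl)hexadecan-1-ol (racemic) | CCCCCCCCCCCCCCCC(O)c1c(OC)cccc1OC
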